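The route rests on one disconnection: the C1–OMe and C4–O bonds of the cyclohexene ring (C1 is CH–OMe, C2 the vinylic CH, C3 the carbon bearing the benzoyloxymethyl carbon C7, C4 CH–OH, C5 CH–OBz, C6 CH–OH). These two oxygens stand 1,4-trans across the C2=C3 alkene, the pattern left by a palladium/benzoquinone 1,4-oxidation of a C1–C4 diene. In one operation the key step joins the diene, methanol and acetic acid, forms both C–O bonds and sets C1 and C4 under control of the trans C5/C6 oxygens. Its precursor is the chorismate-type 5-benzoyloxy-6-silyloxy-3-(benzoyloxymethyl)cyclohexa-1,3-diene, reached from shikimic acid by a sulfenate–sulfoxide 1,4-dehydration.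

Key step: step 7

Remark on numbering: compounds 13, 15, 17 and 18 use the ring numbering given above. Compounds 1–12 use shikimate numbering (C1 = alkene carbon bearing C7, C2 = vinylic CH, C3 = allylic CH–O, C4, C5, C6 = CH2). Target C5 is shikimate C5 and target C6 is shikimate C4.

Remark on the chemistry: the shikimate C6 hydrogens are not acidified by the C1 substituent (it sits on the central carbon of the would-be allyl anion), so the 1,4-elimination is done by a sigmatropic shift and a thermal syn-elimination, not by base.

Remark: palladium-bound species of the catalytic cycle in step 7 are transient catalyst states and are not numbered.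

Step 1
Reactants: 1 (−)-shikimic acid; 2 methanol; 3 2,2-dimethoxypropane
Product: 5 methyl 3,4-O-isopropylidene-shikimate, via methyl shikimate 4 (not isolated)
Conditions: CSA (5 mol %), MeOH, reflux; evaporate; then Me2C(OMe)2, acetone, rt
Reagents that add atoms: methanol CO; 2,2-dimethoxypropane COC(C)(C)OC
Why: Fischer esterification followed in the same flask by acid-catalysed transketalisation, which can bridge only the cis-3,4-diol, so O5 stays free and no stereocentre is touched.

Step 2
Reactants: 5 methyl 3,4-O-isopropylidene-shikimate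
Product: 6 [(3R,4S,5R)-5-hydroxy-3,4-(isopropylidenedioxy)cyclohex-1-en-1-yl]methanol
Conditions: i-Bu2AlH (4 equiv), CH2Cl2, −78 → 0 °C; aq. potassium sodium tartrate
Reagents that add atoms: none
Why: i-Bu2AlH gives clean 1,2-reduction of the conjugated ester to the allylic alcohol, and the acetonide and the O5 aluminium alkoxide are inert.

Step 3
Reactants: 6 acetonide diol; 7 benzoyl chloride
Product: 8 [(3R,4S,5R)-5-(benzoyloxy)-3,4-(isopropylidenedioxy)cyclohex-1-en-1-yl]methyl benzoate
Conditions: BzCl (2.4 equiv), pyridine, DMAP (cat.), CH2Cl2, 0 °C → rt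
Reagents that add atoms: benzoyl chloride O=C(Cl)c1ccccc1
Why: DMAP-catalysed O-acylation of the primary allylic and the secondary hydroxyl installs in one operation the two benzoates that the target keeps (C7 and C5).

Step 4
Reactants: 8 dibenzoate acetonide
Product: 9 [(3R,4R,5R)-5-(benzoyloxy)-3,4-dihydroxycyclohex-1-en-1-yl]methyl benzoate
Conditions: AcOH–H2O (4:1), 50 °C
Reagents that add atoms: none
Why: Acid hydrolysis of the cis-fused dioxolane is far faster than benzoate hydrolysis or migration of the trans-disposed O5 benzoate under these mild conditions, so the 3,4-cis-diol is freed with the configuration of shikimic acid intact.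

Step 5
Reactants: 9 diol dibenzoate; 10 2,4-dinitrobenzenesulfenyl chloride
Product: 13 (5R,6R)-5-(benzoyloxy)-3-[(benzoyloxy)methyl]cyclohexa-1,3-dien-6-ol, via allyl sulfenate 11 (not isolated), via allyl sulfoxide 12 (not isolated)
Conditions: 2,4-(O2N)2C6H3SCl (1.1 equiv), Et3N (2.5 equiv), ClCH2CH2Cl, −20 °C → rt, then 60 °C
Reagents that add atoms: none
Why: The allylic, less hindered shikimate C3 hydroxyl should be sulfenylated first, the allyl sulfenate undergoes a suprafacial [2,3]-sigmatropic shift (the reverse of the Mislow–Evans rearrangement) to the tertiary sulfoxide at shikimate C1, and thermal sulfoxide syn-elimination toward the ring CH2 (away from the oxygen-bearing C7) gives the conjugated diene, an overall 1,4-dehydration that leaves both stereocentres (C5, C6) untouched.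

Step 6
Reactants: 13 dienol; 14 tert-butyldimethylsilyl trifluoromethanesulfonate
Product: 15 (5R,6R)-5-(benzoyloxy)-3-[(benzoyloxy)methyl]-6-[(tert-butyldimethylsilyl)oxy]cyclohexa-1,3-diene
Conditions: TBSOTf (1.3 equiv), 2,6-lutidine (2 equiv), CH2Cl2, −78 → 0 °C
Reagents that add atoms: tert-butyldimethylsilyl trifluoromethanesulfonate CC(C)(C)[Si](C)(C)OS(=O)(=O)C(F)(F)F
Why: Silyl triflate with a hindered pyridine base silylates the flanked secondary alcohol quickly at low temperature, conditions too mild for benzoyl migration or aromatisation of the diene.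

Step 7
Reactants: 15 silyl diene; 2 methanol; 16 acetic acid
Product: 17 (1S,4S,5R,6R)-4-acetoxy-5-(benzoyloxy)-3-[(benzoyloxy)methyl]-6-[(tert-butyldimethylsilyl)oxy]-1-methoxycyclohex-2-ene
Conditions: Pd(OAc)2 (10 mol %), p-benzoquinone (2 equiv), MeOH–AcOH (5:1), 20 °C; no chloride, no strong acid
Reagents that add atoms: methanol CO; acetic acid CC(=O)O
Why: Proposed new method: divalent palladium binds the less substituted C1=C2 alkene of 15 on the face away from the C5 benzoate, methanol adds from outside to C1 (anti to the metal) to give a 1-methoxy-η3-allylpalladium acetate spanning C2–C4, benzoquinone coordination then drives migration of the palladium-bound acetate to C4 on the metal face, and benzoquinone returns the zerovalent palladium so released to the divalent state. The closest known reaction types are the chloride-free palladium/benzoquinone trans-1,4-diacetoxylation and the 1,4-dialkoxylation of cyclohexa-1,3-dienes and the intramolecular alkoxy–acetoxylation of tethered dienols; the intermolecular pairing of an alcohol with a carboxylate is what is new. No ring is closed. C1 is set by the anti attack of methanol, whose face is fixed by the trans C5/C6 pattern (methanol enters opposite the adjacent C6 silyloxy group while the metal sits opposite the C5 benzoate, so both substituents favour the same complex), and C4 is set by the cis migration of acetate, which places it trans to the C1 methoxy group and trans to the C5 benzoate. The step needs methanol at C1 rather than C4, 1,4- rather than 1,2-addition and methanol before acetate: the first is secured by the C3 substituent and the C5 benzoate that flank C4, the second by delivery of acetate to the allyl terminus remote from the methoxy-bearing carbon as in the known cases, and the third by methanol in large excess as co-solvent with neither chloride nor strong acid present, so that the second oxygen comes from bound acetate and not from solvent.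

Step 8
Reactants: 17 acetate silyl ether
Product: 18 (1S,4S,5R,6R)-5-(benzoyloxy)-3-[(benzoyloxy)methyl]-1-methoxycyclohex-2-ene-4,6-diol
Conditions: HCl (ca. 0.5 M in MeOH), CH2Cl2, 0 °C → rt
Reagents that add atoms: none
Why: Acid-catalysed methanolysis cleaves the secondary silyl ether and transesterifies the acetate much faster than the conjugated benzoates, and the non-basic medium should suppress benzoyl migration onto the freed C4 and C6 hydroxyls, with no stereocentre touched.

Compound list

1 | (−)-shikimic acid, (3R,4S,5R)-3,4,5-trihydroxycyclohex-1-ene-1-carboxylic acid | C1[C@H]([C@@H]([C@@H](C=C1C(=O)O)O)O)O | starting material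
2 | methanol | CO | starting material
3 | 2,2-dimethoxypropane | COC(C)(C)OC | starting material
4 | methyl shikimate, methyl (3R,4S,5R)-3,4,5-trihydroxycyclohex-1-ene-1-carboxylate | C1[C@H]([C@@H]([C@@H](C=C1C(=O)OC)O)O)O | intermediate (not isolated)
5 | methyl 3,4-O-isopropylidene-shikimate, methyl (3R,4S,5R)-5-hydroxy-3,4-(isopropylidenedioxy)cyclohex-1-ene-1-carboxylate | C1[C@H]([C@@H]([C@@H](C=C1C(=O)OC)O2)OC2(C)C)O | intermediate
6 | [(3R,4S,5R)-5-hydroxy-3,4-(isopropylidenedioxy)cyclohex-1-en-1-yl]methanol | C1[C@H]([C@@H]([C@@H](C=C1CO)O2)OC2(C)C)O | intermediate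
7 | benzoyl chloride | O=C(Cl)c1ccccc1 | starting material
8 | [(3R,4S,5R)-5-(benzoyloxy)-3,4-(isopropylidenedioxy)cyclohex-1-en-1-yl]methyl benzoate | C1[C@H]([C@@H]([C@@H](C=C1COC(=O)c3ccccc3)O2)OC2(C)C)OC(=O)c4ccccc4 | intermediate
9 | [(3R,4R,5R)-5-(benzoyloxy)-3,4-dihydroxycyclohex-1-en-1-yl]methyl benzoate (3,4-cis, 4,5-trans, as in shikimic acid) | C1[C@H]([C@@H]([C@@H](C=C1COC(=O)c2ccccc2)O)O)OC(=O)c3ccccc3 | intermediate
10 | 2,4-dinitrobenzenesulfenyl chloride | ClSc1ccc(cc1[N+](=O)[O-])[N+](=O)[O-] | starting material
11 | allyl sulfenate, [(3R,4S,5R)-5-(benzoyloxy)-3-[(2,4-dinitrophenyl)sulfanyloxy]-4-hydroxycyclohex-1-en-1-yl]methyl benzoate | C1[C@H]([C@@H]([C@@H](C=C1COC(=O)c2ccccc2)OSc4ccc(cc4[N+](=O)[O-])[N+](=O)[O-])O)OC(=O)c3ccccc3 | intermediate (not isolated)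
12 | allyl sulfoxide, [(1R,4R,5R)-5-(benzoyloxy)-1-[(2,4-dinitrophenyl)sulfinyl]-4-hydroxycyclohex-2-en-1-yl]methyl benzoate (sulfur on the ring face that carried the C3 oxygen; configuration at sulfur undefined) | C1[C@H]([C@@H](C=C[C@]1(COC(=O)c2ccccc2)S(=O)c4ccc(cc4[N+](=O)[O-])[N+](=O)[O-])O)OC(=O)c3ccccc3 | intermediate (not isolated)
13 | (5R,6R)-5-(benzoyloxy)-3-[(benzoyloxy)methyl]cyclohexa-1,3-dien-6-ol (5,6-trans) | C1=CC(COC(=O)c2ccccc2)=C[C@@H](OC(=O)c2ccccc2)[C@@H]1O | intermediate
14 | tert-butyldimethylsilyl trifluoromethanesulfonate | CC(C)(C)[Si](C)(C)OS(=O)(=O)C(F)(F)F | starting material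
15 | (5R,6R)-5-(benzoyloxy)-3-[(benzoyloxy)methyl]-6-[(tert-butyldimethylsilyl)oxy]cyclohexa-1,3-diene (precursor of the key step) | C1=CC(COC(=O)c2ccccc2)=C[C@@H](OC(=O)c2ccccc2)[C@@H]1O[Si](C)(C)C(C)(C)C | intermediate
16 | acetic acid | CC(=O)O | starting material
17 | (1S,4S,5R,6R)-4-acetoxy-5-(benzoyloxy)-3-[(benzoyloxy)methyl]-6-[(tert-butyldimethylsilyl)oxy]-1-methoxycyclohex-2-ene (all neighbouring oxygens trans) | CO[C@H]1C=C(COC(=O)c2ccccc2)[C@H](OC(C)=O)[C@@H](OC(=O)c2ccccc2)[C@@H]1O[Si](C)(C)C(C)(C)C | intermediate
18 | (1S,4S,5R,6R)-5-(benzoyloxy)-3-[(benzoyloxy)methyl]-1-methoxycyclohex-2-ene-4,6-diol, equal to [(3S,4R,5R,6S)-5-(benzoyloxy)-4,6-dihydroxy-3-methoxycyclohex-1-en-1-yl]methyl benzoate | CO[C@H]1C=C(COC(=O)c2ccccc2)[C@H](O)[C@@H](OC(=O)c2ccccc2)[C@@H]1O | target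

Total step count: 8 steps.
Longest linear sequence: 8 steps (fully linear from shikimic acid).

Steps most likely to fail

Step 7. The catalytic three-component reaction may lose the order of nucleophile entry, with acetate adding first or methanol adding twice by external attack, so that diacetoxy, dimethoxy or regioisomeric adducts form beside 17. In the fallback the two C–O bonds are made in separate, known operations on stoichiometric palladium. Setting out from 15, methoxypalladation with Na2PdCl4 in methanol (NaHCO3, rt), the classical alkoxypalladation of a 1,3-diene in which methanol is the only nucleophile, should give the chloride-bridged dimer of the (2–4-η)-1-methoxycyclohexenylpalladium complex F1, with the methoxy group anti to the metal. Chloride abstraction with AgOAc and addition of p-benzoquinone in acetic acid should then induce the known cis migration of acetate from palladium to C4, and the route is rejoined at 17.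

Step 5. The syn-elimination may run toward the exocyclic C7 hydrogens, or the sulfenyl chloride may add to the electron-rich diene or react at the C4 hydroxyl. In the fallback the dehydration is moved to the ester oxidation level, where the sulfoxide carbon has no exocyclic hydrogen and the diene is electron-poor. Setting out from 5, pivaloylation of O5 (PivCl, pyridine, DMAP) should give methyl 5-O-pivaloyl-3,4-O-isopropylidene-shikimate F2, and aqueous acetic acid should free the 3,4-diol F3. The same sulfenyl chloride/Et3N treatment should pass through the allyl sulfenate F4 and the α-sulfinyl ester F5 to the dienol ester F6, which can eliminate only into the ring. Silylation (TBSOTf, 2,6-lutidine) should give the silyl ether F7, and excess i-Bu2AlH should reduce the ester and cleave the pivalate in one operation to the diene diol F8. Double benzoylation (BzCl, pyridine, DMAP) rejoins the route at 15.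

Step 8. Methanolysis of the hindered C4 acetate may be too slow relative to loss of a benzoate, benzoyl migration onto the freed hydroxyls, or acid-induced allylic exchange at C1. In the fallback the two groups are removed separately under buffered or neutral conditions. Setting out from 17, HF·pyridine in THF should remove only the silyl ether to give the 4-O-acetyl alcohol F9. A lipase (Candida antarctica lipase B, phosphate buffer pH 7 with acetone as co-solvent) should then hydrolyse the alkyl acetate and leave the aryl esters, rejoining the route at 18.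

Further compounds

F1 | step 7 | di-μ-chloro-bis{(2,3,4-η)-(1S,5R,6S)-5-(benzoyloxy)-3-[(benzoyloxy)methyl]-6-[(tert-butyldimethylsilyl)oxy]-1-methoxycyclohex-2-en-4-yl}dipalladium, palladium anti to the methoxy group | CO[C@H]1C=C(COC(=O)c2ccccc2)[CH-][C@@H](OC(=O)c2ccccc2)[C@@H]1O[Si](C)(C)C(C)(C)C.CO[C@H]1C=C(COC(=O)c2ccccc2)[CH-][C@@H](OC(=O)c2ccccc2)[C@@H]1O[Si](C)(C)C(C)(C)C.[Cl-].[Cl-].[Pd+2].[Pd+2]
F2 | step 5 | methyl (3R,4S,5R)-3,4-(isopropylidenedioxy)-5-(pivaloyloxy)cyclohex-1-ene-1-carboxylate | C1[C@H]([C@@H]([C@@H](C=C1C(=O)OC)O2)OC2(C)C)OC(=O)C(C)(C)C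
F3 | step 5 | methyl (3R,4R,5R)-3,4-dihydroxy-5-(pivaloyloxy)cyclohex-1-ene-1-carboxylate | C1[C@H]([C@@H]([C@@H](C=C1C(=O)OC)O)O)OC(=O)C(C)(C)C
F4 | step 5 | methyl (3R,4S,5R)-3-[(2,4-dinitrophenyl)sulfanyloxy]-4-hydroxy-5-(pivaloyloxy)cyclohex-1-ene-1-carboxylate | C1[C@H]([C@@H]([C@@H](C=C1C(=O)OC)OSc2ccc(cc2[N+](=O)[O-])[N+](=O)[O-])O)OC(=O)C(C)(C)C
F5 | step 5 | methyl (1R,4R,5R)-1-[(2,4-dinitrophenyl)sulfinyl]-4-hydroxy-5-(pivaloyloxy)cyclohex-2-ene-1-carboxylate (sulfur configuration undefined) | C1[C@H]([C@@H](C=C[C@]1(C(=O)OC)S(=O)c2ccc(cc2[N+](=O)[O-])[N+](=O)[O-])O)OC(=O)C(C)(C)C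
F6 | step 5 | methyl (5R,6R)-6-hydroxy-5-(pivaloyloxy)cyclohexa-1,3-diene-3-carboxylate (target numbering) | C1=CC(C(=O)OC)=C[C@@H](OC(=O)C(C)(C)C)[C@@H]1O
F7 | step 5 | methyl (5R,6R)-6-[(tert-butyldimethylsilyl)oxy]-5-(pivaloyloxy)cyclohexa-1,3-diene-3-carboxylate (target numbering) | C1=CC(C(=O)OC)=C[C@@H](OC(=O)C(C)(C)C)[C@@H]1O[Si](C)(C)C(C)(C)C
F8 | step 5 | (5R,6R)-6-[(tert-butyldimethylsilyl)oxy]-3-(hydroxymethyl)cyclohexa-1,3-dien-5-ol (target numbering) | C1=CC(CO)=C[C@@H](O)[C@@H]1O[Si](C)(C)C(C)(C)C
F9 | step 8 | (1S,4S,5S,6R)-4-acetoxy-5-(benzoyloxy)-3-[(benzoyloxy)methyl]-1-methoxycyclohex-2-en-6-ol | CO[C@H]1C=C(COC(=O)c2ccccc2)[C@H](OC(C)=O)[C@@H](OC(=O)c2ccccc2)[C@@H]1O
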